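**Plan**
- In the flavanone, C3 of ring C is a methylene bonded to the aryl ketone carbon C4. Written as its enol silane, C3=C4 is a ring alkene of a 4-silyloxy-2H-chromene and O1–C2 is a branched allyl aryl ether, so the retrosynthesis cuts C3=C4 first (metathesis) and O1–C2 second (allylic etherification).
- The ring B cinnamyl carbonate is cut further at its alkene (olefination of a benzaldehyde) and at the aryl–prenyl bond (cross-coupling of an aryl bromide).
- Forward, ring B is built linearly from 3-bromo-4,5-dihydroxybenzaldehyde (methylation, MOM protection, prenylation, two-carbon homologation, carbonate); ring A is 2',4'-dihydroxyacetophenone as its 4'-MOM ether.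
- The two arenes are joined at O1–C2, the acetyl group is converted into its silyl enol ether, and ring C, the only ring formed, is closed by metathesis; acid then releases the ketone and both phenols.
- The single stereocentre C2 (S) is set by the chiral phosphoramidite ligand in the iridium-catalysed etherification and is carried unchanged to the target.

Key step: step 10

Assumption: the (Sa,Sc,Sc) enantiomer of the binaphthol/bis(1-phenylethyl)amine phosphoramidite is taken to deliver the (S)-configured branched ether from an aryl-substituted allyl carbonate; should the sense of induction be the opposite, the (Ra,Rc,Rc) ligand is used instead.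

**Step 1**
Reactants: 1 3-bromo-4,5-dihydroxybenzaldehyde
Product: 2 3-bromo-5-hydroxy-4-methoxybenzaldehyde
Conditions: MeI (1.2 equiv), Li2CO3, DMF, 40 °C
Reagents that add atoms: iodomethane (MeI), CI
Why: The 4-hydroxyl, para to the formyl group and flanked by bromine, is the more acidic phenol, so the weak base Li2CO3 should form only its phenoxide and Williamson O-methylation should occur there selectively.

**Step 2**
Reactants: 2 3-bromo-5-hydroxy-4-methoxybenzaldehyde
Product: 3 3-bromo-4-methoxy-5-(methoxymethoxy)benzaldehyde
Conditions: MOMCl, i-Pr2NEt, CH2Cl2, 0 °C to rt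
Reagents that add atoms: chloromethyl methyl ether (MOMCl), COCCl
Why: O-Alkylation of the remaining phenol with the chloromethyl ether (acetal protection) gives a MOM ether that tolerates the basic, hydridic and organometallic steps ahead and is removed by dilute acid at the end.

**Step 3**
Reactants: 3 3-bromo-4-methoxy-5-(methoxymethoxy)benzaldehyde; 4 tributyl(3-methylbut-2-enyl)stannane
Product: 5 4-methoxy-3-(methoxymethoxy)-5-(3-methylbut-2-enyl)benzaldehyde
Conditions: Pd(PPh3)4 (5 mol%), DMF, 95 °C
Reagents that add atoms: none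
Why: Stille cross-coupling, in which zerovalent palladium inserts into the aryl C–Br bond, the allylic stannane transmetalates and reductive elimination at the less hindered CH2 terminus should give the linear prenyl arene while aldehyde and acetal stay untouched under the neutral conditions.

**Step 4**
Reactants: 5 4-methoxy-3-(methoxymethoxy)-5-(3-methylbut-2-enyl)benzaldehyde; 6 triethyl phosphonoacetate
Product: 8 ethyl (E)-3-[4-methoxy-3-(methoxymethoxy)-5-(3-methylbut-2-enyl)phenyl]prop-2-enoate, via sodium phosphonate carbanion 7 (not isolated)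
Conditions: NaH, THF, 0 °C; then 5, 0 °C to rt
Reagents that add atoms: none
Why: Horner–Wadsworth–Emmons olefination of an aromatic aldehyde with a stabilised phosphonate carbanion should give the (E)-cinnamate as the thermodynamically preferred alkene.

**Step 5**
Reactants: 8 ethyl (E)-3-[4-methoxy-3-(methoxymethoxy)-5-(3-methylbut-2-enyl)phenyl]prop-2-enoate
Product: 9 (E)-3-[4-methoxy-3-(methoxymethoxy)-5-(3-methylbut-2-enyl)phenyl]prop-2-en-1-ol
Conditions: i-Bu2AlH (2.3 equiv), CH2Cl2, −78 °C; aq. KNaC4H4O6 (potassium sodium tartrate) work-up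
Reagents that add atoms: none
Why: Low-temperature 1,2-reduction of the conjugated ester with the aluminium hydride should give the allylic alcohol without affecting either alkene or the acetal.

**Step 6**
Reactants: 9 (E)-3-[4-methoxy-3-(methoxymethoxy)-5-(3-methylbut-2-enyl)phenyl]prop-2-en-1-ol
Product: 10 methyl (E)-3-[4-methoxy-3-(methoxymethoxy)-5-(3-methylbut-2-enyl)phenyl]prop-2-enyl carbonate
Conditions: ClCO2Me, pyridine, CH2Cl2, 0 °C
Reagents that add atoms: methyl chloroformate, COC(=O)Cl
Why: Acylation of the primary allylic alcohol with the chloroformate installs the carbonate leaving group required for ionisation in the allylic substitution.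

**Step 7**
Reactants: 11 2',4'-dihydroxyacetophenone
Product: 12 1-[2-hydroxy-4-(methoxymethoxy)phenyl]ethanone
Conditions: MOMCl (1.1 equiv), K2CO3, acetone, rt
Reagents that add atoms: chloromethyl methyl ether (MOMCl), COCCl
Why: The 2'-hydroxyl is held in a hydrogen bond to the acetyl oxygen and is much less nucleophilic, so Williamson-type alkylation with one equivalent of the chloromethyl ether should take place only at the 4'-hydroxyl.

**Step 8**
Reactants: 10 methyl (E)-3-[4-methoxy-3-(methoxymethoxy)-5-(3-methylbut-2-enyl)phenyl]prop-2-enyl carbonate; 12 1-[2-hydroxy-4-(methoxymethoxy)phenyl]ethanone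
Product: 14 1-[2-[(1S)-1-[4-methoxy-3-(methoxymethoxy)-5-(3-methylbut-2-enyl)phenyl]prop-2-enoxy]-4-(methoxymethoxy)phenyl]ethanone, via sodium aryloxide 13 (not isolated)
Conditions: 12, NaH, THF, 0 °C; then 10, [Ir(cod)Cl]2 (2 mol%), (Sa,Sc,Sc)-O,O'-(1,1'-binaphthyl-2,2'-diyl) N,N-bis(1-phenylethyl)phosphoramidite (4 mol%, pre-activated with n-PrNH2), THF, rt
Reagents that add atoms: none
Why: Iridium-catalysed asymmetric allylic etherification (an allylic substitution of the Tsuji–Trost family): the cyclometalated catalyst formed from [Ir(cod)Cl]2 and the phosphoramidite ionises the linear carbonate to an allyl complex, and the aryloxide attacks its aryl-substituted terminus to give the branched ether, the ligand fixing the face of attack and so the S configuration of the future C2; the reaction is stopped once 10 is consumed so that the stabilised aryloxide is not expelled again.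

**Step 9**
Reactants: 14 1-[2-[(1S)-1-[4-methoxy-3-(methoxymethoxy)-5-(3-methylbut-2-enyl)phenyl]prop-2-enoxy]-4-(methoxymethoxy)phenyl]ethanone
Product: 16 tert-butyl-[1-[2-[(1S)-1-[4-methoxy-3-(methoxymethoxy)-5-(3-methylbut-2-enyl)phenyl]prop-2-enoxy]-4-(methoxymethoxy)phenyl]ethenoxy]dimethylsilane, via potassium enolate 15 (not isolated)
Conditions: KN(SiMe3)2 (1.1 equiv), THF, −78 °C; then TBSCl, −78 to 0 °C
Reagents that add atoms: tert-butyldimethylsilyl chloride (TBSCl), CC(C)(C)[Si](C)(C)Cl
Why: Silyl enol ether formation by enolate trapping: the methyl ketone is by far the most acidic C–H site, so the hindered amide base should give only its enolate, which is O-silylated to the 1,1-disubstituted enol silane without disturbing the ether stereocentre.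

**Step 10**
Reactants: 16 tert-butyl-[1-[2-[(1S)-1-[4-methoxy-3-(methoxymethoxy)-5-(3-methylbut-2-enyl)phenyl]prop-2-enoxy]-4-(methoxymethoxy)phenyl]ethenoxy]dimethylsilane
Product: 17 tert-butyl-[[(2S)-2-[4-methoxy-3-(methoxymethoxy)-5-(3-methylbut-2-enyl)phenyl]-7-(methoxymethoxy)-2H-chromen-4-yl]oxy]dimethylsilane
Conditions: second-generation Grubbs catalyst RuCl2(=CHPh)(H2IMes)(PCy3) (5–10 mol%), degassed toluene (5 mM), 60 °C
Reagents that add atoms: none
Why: The ruthenium benzylidene should first exchange with the monosubstituted vinyl group to place the alkylidene on the carbon next to C2; intramolecular [2+2] cycloaddition with the 1,1-disubstituted silyl enol ether and cycloreversion of the ruthenacyclobutane then form C3=C4 and release [Ru]=CH2, which turns over with loss of ethylene. The closest known reaction type is ring-closing metathesis of silyl enol ethers with terminal alkenes to cyclic enol silanes, together with the established closure of 2H-chromenes from allyl aryl ethers. Ring C is closed as a six-membered ring with the new double bond endocyclic, the ortho relationship of O1 and the enol ether on ring A holding both alkenes within reach. No stereocentre is created, and the allylic C2 centre from step 8 takes part in no bond change. The step needs the vinyl/enol ether pair to react in preference to the trisubstituted prenyl alkene: that alkene initiates slowly, cannot form an unstrained ring with either partner, and high dilution suppresses its intermolecular cross-metathesis. The metallacycle regiochemistry leaves ruthenium on the unsubstituted CH2 and not on the oxygen-bearing carbon, so no inert heteroatom-stabilised carbene should build up, and moderate temperature limits hydride-induced isomerisation of the allyl ether.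

**Step 11**
Reactants: 17 tert-butyl-[[(2S)-2-[4-methoxy-3-(methoxymethoxy)-5-(3-methylbut-2-enyl)phenyl]-7-(methoxymethoxy)-2H-chromen-4-yl]oxy]dimethylsilane
Product: 19 erylatissin C [(2S)-7-hydroxy-2-[3-hydroxy-4-methoxy-5-(3-methylbut-2-enyl)phenyl]-2,3-dihydrochromen-4-one], via bis-MOM flavanone 18 (not isolated)
Conditions: 3 M aq. HCl, MeOH, rt to 40 °C
Reagents that add atoms: none
Why: Acid hydrolysis of the enol silane (protonation at C3, loss of silicon) gives the C4 ketone and the same acid cleaves both MOM acetals by acetal methanolysis; the O1–C2 bond is not broken under mild acid so the S configuration should be kept, and the prenyl alkene has no ortho hydroxyl with which to cyclise.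

**Compound list**
1 | 3-bromo-4,5-dihydroxybenzaldehyde | O=Cc1cc(O)c(O)c(Br)c1 | starting material
2 | 3-bromo-5-hydroxy-4-methoxybenzaldehyde | COc1c(O)cc(C=O)cc1Br | intermediate
3 | 3-bromo-4-methoxy-5-(methoxymethoxy)benzaldehyde | COCOc1cc(C=O)cc(Br)c1OC | intermediate
4 | tributyl(3-methylbut-2-enyl)stannane | CCCC[Sn](CCCC)(CCCC)CC=C(C)C | starting material
5 | 4-methoxy-3-(methoxymethoxy)-5-(3-methylbut-2-enyl)benzaldehyde | COCOc1cc(C=O)cc(CC=C(C)C)c1OC | intermediate
6 | triethyl phosphonoacetate | CCOC(=O)CP(=O)(OCC)OCC | starting material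
7 | sodium salt of triethyl phosphonoacetate (phosphonate carbanion) | CCOC(=O)[CH-]P(=O)(OCC)OCC.[Na+] | intermediate
8 | ethyl (E)-3-[4-methoxy-3-(methoxymethoxy)-5-(3-methylbut-2-enyl)phenyl]prop-2-enoate | CCOC(=O)/C=C/c1cc(OCOC)c(OC)c(CC=C(C)C)c1 | intermediate
9 | (E)-3-[4-methoxy-3-(methoxymethoxy)-5-(3-methylbut-2-enyl)phenyl]prop-2-en-1-ol | OC/C=C/c1cc(OCOC)c(OC)c(CC=C(C)C)c1 | intermediate
10 | methyl (E)-3-[4-methoxy-3-(methoxymethoxy)-5-(3-methylbut-2-enyl)phenyl]prop-2-enyl carbonate | COC(=O)OC/C=C/c1cc(OCOC)c(OC)c(CC=C(C)C)c1 | intermediate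
11 | 2',4'-dihydroxyacetophenone | CC(=O)c1ccc(O)cc1O | starting material
12 | 1-[2-hydroxy-4-(methoxymethoxy)phenyl]ethanone | CC(=O)c1ccc(OCOC)cc1O | intermediate
13 | sodium 2-acetyl-5-(methoxymethoxy)phenolate | CC(=O)c1ccc(OCOC)cc1[O-].[Na+] | intermediate
14 | 1-[2-[(1S)-1-[4-methoxy-3-(methoxymethoxy)-5-(3-methylbut-2-enyl)phenyl]prop-2-enoxy]-4-(methoxymethoxy)phenyl]ethanone | C=C[C@H](Oc1cc(OCOC)ccc1C(C)=O)c1cc(OCOC)c(OC)c(CC=C(C)C)c1 | intermediate
15 | potassium 1-[2-[(1S)-1-[4-methoxy-3-(methoxymethoxy)-5-(3-methylbut-2-enyl)phenyl]prop-2-enoxy]-4-(methoxymethoxy)phenyl]ethenolate | C=C[C@H](Oc1cc(OCOC)ccc1C(=C)[O-])c1cc(OCOC)c(OC)c(CC=C(C)C)c1.[K+] | intermediate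
16 | tert-butyl-[1-[2-[(1S)-1-[4-methoxy-3-(methoxymethoxy)-5-(3-methylbut-2-enyl)phenyl]prop-2-enoxy]-4-(methoxymethoxy)phenyl]ethenoxy]dimethylsilane | C=C[C@H](Oc1cc(OCOC)ccc1C(=C)O[Si](C)(C)C(C)(C)C)c1cc(OCOC)c(OC)c(CC=C(C)C)c1 | intermediate
17 | tert-butyl-[[(2S)-2-[4-methoxy-3-(methoxymethoxy)-5-(3-methylbut-2-enyl)phenyl]-7-(methoxymethoxy)-2H-chromen-4-yl]oxy]dimethylsilane | CC(C)(C)[Si](C)(C)OC1=C[C@@H](c2cc(OCOC)c(OC)c(CC=C(C)C)c2)Oc2cc(OCOC)ccc21 | intermediate
18 | (2S)-2-[4-methoxy-3-(methoxymethoxy)-5-(3-methylbut-2-enyl)phenyl]-7-(methoxymethoxy)-2,3-dihydrochromen-4-one | COCOc1cc([C@@H]2CC(=O)c3ccc(OCOC)cc3O2)cc(CC=C(C)C)c1OC | intermediate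
19 | erylatissin C, (2S)-7-hydroxy-2-[3-hydroxy-4-methoxy-5-(3-methylbut-2-enyl)phenyl]-2,3-dihydrochromen-4-one | COc1c(O)cc([C@@H]2CC(=O)c3ccc(O)cc3O2)cc1CC=C(C)C | target

**Step count**
Total: 11 steps. Longest linear sequence: 10 steps (from 1 through steps 1–6 and 8–11); the ring A branch contributes step 7.

**Steps most likely to fail**

Step 8. The acyl-stabilised, chelating aryloxide may attack the allyl complex slowly and, being a good leaving group, may be expelled again from the product by the iridium catalyst. That would erode enantiomeric purity and let the material drift to the linear cinnamyl ether. The fallback lowers the oxidation level of the nucleophile; it sets out from 12 and rejoins the route at 14. Ketone 12 is reduced with NaBH4 in MeOH at 0 °C to 2-(1-hydroxyethyl)-5-(methoxymethoxy)phenol F1. One equivalent of NaH converts it into sodium 2-(1-hydroxyethyl)-5-(methoxymethoxy)phenolate F2, an ordinary ortho-alkyl aryloxide that is more nucleophilic and a much poorer leaving group than 13. The same etherification with carbonate 10 ([Ir(cod)Cl]2 and the phosphoramidite, THF, rt) should give 1-[2-[(1S)-1-[4-methoxy-3-(methoxymethoxy)-5-(3-methylbut-2-enyl)phenyl]prop-2-enoxy]-4-(methoxymethoxy)phenyl]ethanol F3 as both carbinol epimers. Oxidation of the benzylic alcohol with Dess–Martin periodinane (NaHCO3, CH2Cl2) converges both epimers on ketone 14.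

Step 10. The hindered, electron-rich 1,1-disubstituted enol silane may engage the ruthenium alkylidene too slowly, so that catalyst decay, loss of the silyl group or hydride-induced isomerisation of the allyl ether wins. The fallback closes ring C at O1–C2 instead; it sets out from 12 and 5 and rejoins the route at 18. Claisen–Schmidt condensation of 12 with aldehyde 5 (KOH, EtOH, rt) should give (E)-1-[2-hydroxy-4-(methoxymethoxy)phenyl]-3-[4-methoxy-3-(methoxymethoxy)-5-(3-methylbut-2-enyl)phenyl]prop-2-en-1-one F4. NaOAc in refluxing EtOH closes the ring by intramolecular oxa-Michael addition to racemic 2-[4-methoxy-3-(methoxymethoxy)-5-(3-methylbut-2-enyl)phenyl]-7-(methoxymethoxy)-2,3-dihydrochromen-4-one F5. Preparative chromatography on a chiral stationary phase separates 18 from (2R)-2-[4-methoxy-3-(methoxymethoxy)-5-(3-methylbut-2-enyl)phenyl]-7-(methoxymethoxy)-2,3-dihydrochromen-4-one F6, which is returned to the NaOAc equilibration. Compound 18 is then deprotected under the conditions of step 11.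

Step 11. During the time needed to cleave two aryl MOM ethers, protic acid may cause reversible opening of the pyranone ring, with partial loss of configuration at C2, or addition of HCl or methanol across the prenyl alkene. The fallback separates the two deprotections and avoids strong protic acid; it sets out from 17 and ends at 19. Aqueous AcOH in THF at rt should hydrolyse only the enol silane, giving ketone 18, which is isolated. TMSOTf and 2,2'-bipyridyl in CH2Cl2 at 0 °C then convert both aryl MOM ethers into silyl ethers, giving (2S)-2-[4-methoxy-5-(3-methylbut-2-enyl)-3-(trimethylsilyloxy)phenyl]-7-(trimethylsilyloxy)-2,3-dihydrochromen-4-one F7. Water in the work-up hydrolyses these aryl silyl ethers to 19.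

**Further compounds**
F1 | step 8 | 2-(1-hydroxyethyl)-5-(methoxymethoxy)phenol | CC(O)c1ccc(OCOC)cc1O
F2 | step 8 | sodium 2-(1-hydroxyethyl)-5-(methoxymethoxy)phenolate | CC(O)c1ccc(OCOC)cc1[O-].[Na+]
F3 | step 8 | 1-[2-[(1S)-1-[4-methoxy-3-(methoxymethoxy)-5-(3-methylbut-2-enyl)phenyl]prop-2-enoxy]-4-(methoxymethoxy)phenyl]ethanol (both carbinol epimers) | C=C[C@H](Oc1cc(OCOC)ccc1C(C)O)c1cc(OCOC)c(OC)c(CC=C(C)C)c1
F4 | step 10 | (E)-1-[2-hydroxy-4-(methoxymethoxy)phenyl]-3-[4-methoxy-3-(methoxymethoxy)-5-(3-methylbut-2-enyl)phenyl]prop-2-en-1-one | COCOc1ccc(C(=O)/C=C/c2cc(OCOC)c(OC)c(CC=C(C)C)c2)c(O)c1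
F5 | step 10 | racemic 2-[4-methoxy-3-(methoxymethoxy)-5-(3-methylbut-2-enyl)phenyl]-7-(methoxymethoxy)-2,3-dihydrochromen-4-one | COCOc1cc(C2CC(=O)c3ccc(OCOC)cc3O2)cc(CC=C(C)C)c1OC
F6 | step 10 | (2R)-2-[4-methoxy-3-(methoxymethoxy)-5-(3-methylbut-2-enyl)phenyl]-7-(methoxymethoxy)-2,3-dihydrochromen-4-one | COCOc1cc([C@H]2CC(=O)c3ccc(OCOC)cc3O2)cc(CC=C(C)C)c1OC
F7 | step 11 | (2S)-2-[4-methoxy-5-(3-methylbut-2-enyl)-3-(trimethylsilyloxy)phenyl]-7-(trimethylsilyloxy)-2,3-dihydrochromen-4-one | COc1c(O[Si](C)(C)C)cc([C@@H]2CC(=O)c3ccc(O[Si](C)(C)C)cc3O2)cc1CC=C(C)C
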